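## Analysis of the target

The target is an unbranched chain of ten benzene rings joined by nine diaryl ether oxygens and carrying twenty-six free phenolic hydroxyls. The rings are lettered A to J from the 2,4,6-trihydroxyphenyl end, and in every ring C1 is the carbon whose ether oxygen points toward ring A (in ring A itself, toward ring B). There is no stereocentre, so the whole task is regiochemistry and C–O bond construction. Rings B, D, F and H carry ether oxygens on C1 and C4, hydroxyls on C3 and C5 and hydrogen on C2 and C6; rings C, E, G and I carry ether oxygens on C1 and C2 and hydroxyls on C3, C4 and C5; ring J is a 3,4,5-trihydroxyphenyl group. Every bridging oxygen therefore joins a carbon with two oxygenated neighbours (C1 of ring A, C4 of rings B, D, F, H, C2 of rings C, E, G, I) to a carbon with at most one ortho substituent. The free polyphenol, with five vicinal triol rings, is oxidised by air, fastest in base, so all hydroxyls must stay masked to the last step, and the masked intermediates are very electron-rich arenes (ring A most of all) that limit the use of strong electrophiles and oxidants. The difficulty is to make nine ether bonds, each hindered on one side, in a repetitive chain where a misplaced ring is hard to detect, at an acceptable step count. The strategy rests on ring F: C1 bears the oxygen from ring E and lies between the CH carbons C2 and C6, while C3, C4 and C5 all bear oxygen, so that C2–C1–C6 is an oxygen-substituted malondialdehyde unit and C3–C4–C5 a 1,3-dioxygenated acetone.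

## Retrosynthetic reasoning

Target 37 is traced back to its permethyl ether 36 by cutting twenty-six O–CH3 bonds. Methyl is chosen because it survives copper catalysis, peracid, alkoxide base and dilute acid, and because Lewis-acid cleavage of aryl methyl ethers leaves diaryl ether bonds intact. The forward step has to cleave all twenty-six ethers and deliver the air-sensitive polyphenol under inert gas.

Compound 36 is cut at the bond between the bridging oxygen and C1 of ring H, giving heptamer phenol 29 and trimer bromide 35. This bond is chosen because the oxygen stays on the hindered carbon (C2 of ring G) as the nucleophile, while the carbon that must accept it has no ortho substituent. A cut one ring earlier, between rings F and G, would be more convergent on paper. It would, however, ask a di-ortho-methoxy phenol to displace an unactivated halide that has an aryloxy group next to it, and the four-ring halide would have to carry its halogen through two further copper couplings. The 7 + 3 division gives the less hindered union and a three-step fragment.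

Bromide 35 is cut at the oxygen–C1 bond of ring J to phenol 33 and boronic acid 34; an oxidative copper coupling at room temperature leaves the C–Br bond alone. Phenol 33 comes from aldehyde 31 by exchange of formyl for hydroxyl, and 31 from bromophenol 30 and iodoaldehyde 2, where the ortho-formyl iodide reacts ahead of the bromide.

Heptamer phenol 29 is taken back to aldehyde 27 and this to hexamer phenol 26 and iodoaldehyde 2. The formyl group serves twice: it activates the neighbouring C–I bond for the coupling and is then converted into the hydroxyl on C2 of ring G.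

Hexamer phenol 26 is cut at C2–C3 and C5–C6 of ring F, which divides the ring into the three-carbon dielectrophile 23 and the three-carbon ketone 24. This is the central disconnection. It removes a whole ring in one operation, it delivers the C4 hydroxyl of ring F already free for the next coupling, and it means that the ring E–O–ring F bond, whose oxygen sits between an aryloxy and a methoxy group, never has to be made by arylation. The forward reaction must join both α-carbons of 24 to the formyl and enamine carbons of 23 and aromatise.

Enaminal 23 is traced to aldehyde 21 and formamide acetal 22, and 21 through acetal 20 to pentamer phenol 18 and bromoacetal 19. The hindered phenol oxygen is thus bonded to a primary sp3 carbon by simple alkylation.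

Pentamer phenol 18 is unravelled ring by ring with one repeating pair of operations: exchange of formyl for hydroxyl (18 from 16, 15 from 13, 12 from 10, 9 from 7, 5 from 3) and a copper-mediated ether coupling in which the chain phenol attacks a halobenzaldehyde (16 from 15 and 2, 13 from 12 and 6, 10 from 9 and 2, 7 from 5 and 6). The para-formyl bromide 6 supplies rings B and D, the ortho-formyl iodide 2 supplies rings C and E, and in each case the position of the formyl group fixes where the next oxygen appears.

Iodoaldehyde 2, needed four times, is cut at its formyl carbon to iodoarene 1; the two open positions of 1 are equivalent, so formylation can give only one isomer.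

## Alternatives that were turned down

Alternative 1: Both C–O bonds of ring H are cut, and ring H is supplied by a dichloroarene bound η6 to cationic cyclopentadienylruthenium, A1. In the forward sense heptamer phenol 29 (as its phenoxide) would displace the unhindered chloride, the ring I–J dimer phenol A2 would then displace the chloride between the two methoxy groups, and the ruthenium-bound decamer A3 would be decomplexed by photolysis and demethylated. In its favour, η6-coordination lets chloroarenes react with phenoxides near room temperature, and the three fragments (7 + 1 + 2 rings) meet in an activated substitution. On this point it is stronger than the unactivated copper coupling of step 20. Against it, the two chlorides of A1 are told apart by sterics alone. The first aryloxy group also deactivates the arene for the second substitution, which must occur at the more hindered carbon with a phenoxide that itself has an ortho aryloxy group. The metal fragment can in addition be captured by the more electron-rich polymethoxy rings of the product, and ruthenium is used stoichiometrically. It also does nothing for the longest part of the work, since 29 is still needed in full. The chosen strategy accepts one unactivated coupling at an unhindered carbon and instead builds ring F from two small acyclic pieces.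

Alternative 2: Ring C is cut at C5–C6 and traced to the 4-hydroxycyclobutenone A4 (racemic at its carbinol carbon), made by adding the 1-aryloxyvinyl anion of the ring A–B dimer to a squaric acid diester. On heating, A4 would open to a dienylketene whose six-electron closure and tautomerisation give the trimer hydroquinone A5 (Moore rearrangement). In its favour, the ring expansion is regiospecific, it places four oxygens on ring C without ambiguity, and it forms the hindered ring B–O–ring C bond by vinylation instead of arylation. For a pentasubstituted ring it is at least as strong a ring-forming step as the one chosen. Against it, A5 has two free hydroxyls, on C2 and C5, of which only the more hindered C2 hydroxyl is to be arylated, so the less hindered one must first be masked selectively. The α-metalation of the aryl vinyl ether competes with methoxy-directed metalation of ring B, A5 is an air-sensitive hydroquinone, and the annulation is spent on the third of ten rings, leaving seven to be added afterwards. The chosen annulation gives a single phenol and sits at the centre of the chain.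

Alternative 3: Ring A is cut at C2–C3 and C5–C6 and made last, from the nonamer aryloxymalonate A6 and dimethyl 3-oxopentanedioate A7, by double Claisen-type acylation to the decamer isophthalate A8. In its favour, the regiochemistry of ring A is as unambiguous as that of ring F in the chosen route, and ring A needs no protecting groups. Against it, the malonate C–H between two esters and an aryloxy group is the most acidic site present, and once it is deprotonated the ester carbonyls are poor acceptors for the two C-acylations. A8 also carries two ester groups that must be hydrolysed and decarboxylated. The annulation is moreover placed at the very end on a nine-ring intermediate, and it builds the one ether (ring A to ring B) that is easiest to make by coupling from purchasable pieces. The chosen strategy uses its ring synthesis on a five-ring substrate, adds no extraneous carbon, and delivers the phenol needed for the next bond.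

Key step: step 14

Assumption: compounds 1, 3, 6, 19, 22, 24, 30 and 34 are taken as purchasable; in all oligomer names every oxygen not otherwise specified is a methyl ether and ring positions follow the numbering defined in the analysis.

Step 1
Reactants: 1 5-iodo-1,2,3-trimethoxybenzene
Product: 2 6-iodo-2,3,4-trimethoxybenzaldehyde
Conditions: Cl2CHOMe, TiCl4, CH2Cl2, −10 to 0 °C; then ice-water
Reagents that add atoms: dichloromethyl methyl ether, COC(Cl)Cl; water, O
Why: Rieche formylation; the two free positions of 1 are equivalent and each is ortho to one methoxy and para to another, so a single aldehyde should form.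

Step 2
Reactants: 3 2,4,6-trimethoxybenzaldehyde
Product: 5 2,4,6-trimethoxyphenol, via 2,4,6-trimethoxyphenyl formate 4 (not isolated)
Conditions: mCPBA, CH2Cl2, 0 °C to rt; aq. Na2S2O3/NaHCO3 wash; then cat. K2CO3, MeOH, argon, rt
Reagents that add atoms: mCPBA (3-chloroperoxybenzoic acid), OOC(=O)c1cccc(Cl)c1
Why: Baeyer–Villiger oxidation of an electron-rich benzaldehyde (Dakin-type); the trimethoxyaryl group migrates in preference to hydride, and the formate is methanolysed only after the peracid is destroyed, which protects the phenol from over-oxidation.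

Step 3
Reactants: 5 2,4,6-trimethoxyphenol; 6 4-bromo-2,6-dimethoxybenzaldehyde
Product: 7 ring A–B dimer aldehyde 2,6-dimethoxy-4-(2,4,6-trimethoxyphenoxy)benzaldehyde
Conditions: CuI (10 mol %), N,N-dimethylglycine·HCl (30 mol %), Cs2CO3, 1,4-dioxane, 100 °C
Reagents that add atoms: none
Why: Ligand-accelerated Ullmann diaryl ether coupling; the bromide is para to the formyl group and has no ortho substituent, so the hindrance lies only on the phenoxide, which monovalent copper tolerates.

Step 4
Reactants: 7 ring A–B dimer aldehyde
Product: 9 ring A–B dimer phenol 2,6-dimethoxy-4-(2,4,6-trimethoxyphenoxy)phenol, via ring A–B dimer formate 8 (not isolated)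
Conditions: mCPBA (1.1 equiv), CH2Cl2, 0 °C; aq. Na2S2O3/NaHCO3 wash; then cat. K2CO3, MeOH–THF, argon, rt
Reagents that add atoms: mCPBA (3-chloroperoxybenzoic acid), OOC(=O)c1cccc(Cl)c1
Why: Baeyer–Villiger oxidation and formate methanolysis as in step 2; the aldehyde flanked by two methoxy groups and para to an aryloxy group is the most readily oxidised site, and a near-stoichiometric charge at 0 °C spares ring A.

Step 5
Reactants: 9 ring A–B dimer phenol; 2 6-iodo-2,3,4-trimethoxybenzaldehyde
Product: 10 ring A–C trimer aldehyde 6-[2,6-dimethoxy-4-(2,4,6-trimethoxyphenoxy)phenoxy]-2,3,4-trimethoxybenzaldehyde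
Conditions: CuI (10 mol %), N,N-dimethylglycine·HCl (30 mol %), Cs2CO3, 1,4-dioxane, 90 °C
Reagents that add atoms: none
Why: Ullmann coupling of a 2,6-dimethoxyphenol with an aryl iodide activated by its ortho formyl group, the classical pairing for ortho-aryloxybenzaldehydes; the iodide carbon has only one ortho substituent.

Step 6
Reactants: 10 ring A–C trimer aldehyde
Product: 12 ring A–C trimer phenol (free OH on C2 of ring C), via ring A–C trimer formate 11 (not isolated)
Conditions: mCPBA (1.1 equiv), CH2Cl2, 0 °C; aq. Na2S2O3/NaHCO3 wash; then cat. K2CO3, MeOH–THF, argon, rt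
Reagents that add atoms: mCPBA (3-chloroperoxybenzoic acid), OOC(=O)c1cccc(Cl)c1
Why: Baeyer–Villiger oxidation; the formyl-bearing carbon has ortho methoxy, ortho aryloxy and para methoxy groups, so aryl migration to the formate should be fast, and methanolysis frees the hydroxyl exactly where ring D must be attached.

Step 7
Reactants: 12 ring A–C trimer phenol; 6 4-bromo-2,6-dimethoxybenzaldehyde
Product: 13 ring A–D tetramer aldehyde (CHO on C4 of ring D)
Conditions: CuI (10 mol %), N,N-dimethylglycine·HCl (30 mol %), Cs2CO3, 1,4-dioxane, 100 °C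
Reagents that add atoms: none
Why: Ullmann coupling as in step 3; the phenol is flanked by an aryloxy and a methoxy group, but the para-formyl bromide is unhindered and activated.

Step 8
Reactants: 13 ring A–D tetramer aldehyde
Product: 15 ring A–D tetramer phenol (free OH on C4 of ring D), via ring A–D tetramer formate 14 (not isolated)
Conditions: mCPBA (1.1 equiv), CH2Cl2, 0 °C; aq. Na2S2O3/NaHCO3 wash; then cat. K2CO3, MeOH–THF, argon, rt
Reagents that add atoms: mCPBA (3-chloroperoxybenzoic acid), OOC(=O)c1cccc(Cl)c1
Why: Baeyer–Villiger oxidation and formate methanolysis, the same transformation as step 4 on the same substitution pattern.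

Step 9
Reactants: 15 ring A–D tetramer phenol; 2 6-iodo-2,3,4-trimethoxybenzaldehyde
Product: 16 ring A–E pentamer aldehyde (CHO on C2 of ring E)
Conditions: CuI (10 mol %), N,N-dimethylglycine·HCl (30 mol %), Cs2CO3, 1,4-dioxane, 90 °C
Reagents that add atoms: none
Why: Ullmann coupling as in step 5, a 2,6-dimethoxyphenol with the ortho-formyl iodide.

Step 10
Reactants: 16 ring A–E pentamer aldehyde
Product: 18 ring A–E pentamer phenol (free OH on C2 of ring E), via ring A–E pentamer formate 17 (not isolated)
Conditions: mCPBA (1.1 equiv), CH2Cl2, 0 °C; aq. Na2S2O3/NaHCO3 wash; then cat. K2CO3, MeOH–THF, argon, rt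
Reagents that add atoms: mCPBA (3-chloroperoxybenzoic acid), OOC(=O)c1cccc(Cl)c1
Why: Baeyer–Villiger oxidation and formate methanolysis as in step 6.

Step 11
Reactants: 18 ring A–E pentamer phenol; 19 bromoacetaldehyde diethyl acetal
Product: 20 ring A–E pentamer 2,2-diethoxyethyl ether (on the C2 oxygen of ring E)
Conditions: Cs2CO3, DMF, 110 °C
Reagents that add atoms: none
Why: Williamson ether synthesis; the cesium phenoxide, though flanked on both sides, attacks a primary carbon, which is far less demanding than arylation at the same oxygen.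

Step 12
Reactants: 20 ring A–E pentamer 2,2-diethoxyethyl ether
Product: 21 ring A–E pentamer aryloxyacetaldehyde
Conditions: 1 M HCl, THF, 45 °C, argon; used crude
Reagents that add atoms: water, O
Why: Acid-catalysed acetal hydrolysis; both positions ortho to the ether oxygen on ring E are substituted, so the benzofuran-forming cyclisation known for aryloxyacetaldehyde acetals cannot occur, and dilute aqueous acid keeps intermolecular arene alkylation slow.

Step 13
Reactants: 21 ring A–E pentamer aryloxyacetaldehyde; 22 N,N-dimethylformamide dimethyl acetal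
Product: 23 (Z)-2-(ring A–E pentamer aryloxy)-3-(dimethylamino)prop-2-enal
Conditions: 22 (3 equiv), toluene, 80 °C
Reagents that add atoms: none
Why: Aminomethylenation of an active methylene by an amide acetal; the CH2 between the formyl and aryloxy groups condenses with loss of two methanol, and the push–pull product should settle in the isomer with formyl and dimethylamino groups trans, which is the Z form.

Step 14
Reactants: 23 (Z)-2-(ring A–E pentamer aryloxy)-3-(dimethylamino)prop-2-enal; 24 1,3-dimethoxyacetone
Product: 26 ring A–F hexamer phenol (free OH on C4 of ring F), via open-chain aminodienone 25 (not isolated)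
Conditions: 24 (3 equiv), t-BuOK (3 equiv), THF/t-BuOH, 0 to 60 °C; then AcOH
Reagents that add atoms: none
Why: Base-mediated [3+3] aldol benzannulation, the known condensation of ketones having two α-methylene groups with nitromalonaldehyde, vinamidinium salts or 2-substituted 3-aminoacroleins to para-substituted phenols. The potassium enolate of 24 adds to the formyl carbon of 23 and the aldolate loses water, giving the push–pull aminodienone 25 and the C2–C3 bond of ring F. Because 25 is a vinylogous amide, its formal double bonds rotate easily and it can reach the cisoid geometry in which the remaining methoxymethyl group lies over the enamine carbon. Deprotonation at that α′-carbon gives a trienolate that closes the C5–C6 bond by 6-endo attack on the enamine carbon, equivalent to a thermal six-electron disrotatory electrocyclisation. E1cB loss of dimethylamine from the cyclised enolate and tautomerisation of the cyclohexadienone give the phenol, and this aromatisation makes the sequence irreversible. No stereocentre is formed and, 24 being symmetric, there is no regiochemical choice; the one requirement, that the two bonds come from opposite α-carbons, is met because the first α-carbon is sp2 and no longer acidic after dehydration, and only the other can reach the enamine carbon through a six-membered transition state. Each methoxy group sits on an enolate carbon and not β to one, so methoxide cannot be expelled, and the aryloxy group on C1 is likewise on a carbon of the delocalised system, whereas the amine is β to the ring enolate and leaves. Excess 24 offsets its self-aldol reaction.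

Step 15
Reactants: 26 ring A–F hexamer phenol; 2 6-iodo-2,3,4-trimethoxybenzaldehyde
Product: 27 ring A–G heptamer aldehyde (CHO on C2 of ring G)
Conditions: CuI (10 mol %), N,N-dimethylglycine·HCl (30 mol %), Cs2CO3, 1,4-dioxane, 90 °C
Reagents that add atoms: none
Why: Ullmann coupling as in steps 5 and 9; the new ring F phenol is a 4-aryloxy-2,6-dimethoxyphenol, the same nucleophile type as 9 and 15.

Step 16
Reactants: 27 ring A–G heptamer aldehyde
Product: 29 ring A–G heptamer phenol (free OH on C2 of ring G), via ring A–G heptamer formate 28 (not isolated)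
Conditions: mCPBA (1.1 equiv), CH2Cl2, 0 °C; aq. Na2S2O3/NaHCO3 wash; then cat. K2CO3, MeOH–THF, argon, rt
Reagents that add atoms: mCPBA (3-chloroperoxybenzoic acid), OOC(=O)c1cccc(Cl)c1
Why: Baeyer–Villiger oxidation and formate methanolysis as in steps 6 and 10.

Step 17
Reactants: 30 4-bromo-2,6-dimethoxyphenol; 2 6-iodo-2,3,4-trimethoxybenzaldehyde
Product: 31 ring H–I dimer aldehyde 6-(4-bromo-2,6-dimethoxyphenoxy)-2,3,4-trimethoxybenzaldehyde
Conditions: CuI (10 mol %), N,N-dimethylglycine·HCl (30 mol %), Cs2CO3, 1,4-dioxane, 80 °C
Reagents that add atoms: none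
Why: Chemoselective Ullmann coupling; the C–I bond ortho to the formyl group reacts well below the temperature needed for an aryl bromide, and the bromide of 30 is further deactivated by the para phenoxide oxygen.

Step 18
Reactants: 31 ring H–I dimer aldehyde
Product: 33 ring H–I dimer phenol 6-(4-bromo-2,6-dimethoxyphenoxy)-2,3,4-trimethoxyphenol, via ring H–I dimer formate 32 (not isolated)
Conditions: mCPBA (1.1 equiv), CH2Cl2, 0 °C; aq. Na2S2O3/NaHCO3 wash; then cat. K2CO3, MeOH–THF, argon, rt
Reagents that add atoms: mCPBA (3-chloroperoxybenzoic acid), OOC(=O)c1cccc(Cl)c1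
Why: Baeyer–Villiger oxidation and formate methanolysis; the aryl bromide is inert to peracid and to carbonate in methanol.

Step 19
Reactants: 33 ring H–I dimer phenol; 34 3,4,5-trimethoxyphenylboronic acid
Product: 35 ring H–J trimer bromide 5-bromo-1,3-dimethoxy-2-[3,4,5-trimethoxy-2-(3,4,5-trimethoxyphenoxy)phenoxy]benzene
Conditions: Cu(OAc)2 (2 equiv), 34 (2.5 equiv), pyridine, 4 Å MS, CH2Cl2, rt
Reagents that add atoms: none
Why: Chan–Lam coupling; the aryl group is transferred from boron to the divalent copper phenoxide and the C–O bond forms by reductive elimination from trivalent copper at room temperature, conditions under which an aryl bromide is untouched and phenols with two ortho substituents are known to couple.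

Step 20
Reactants: 29 ring A–G heptamer phenol; 35 ring H–J trimer bromide
Product: 36 permethylated decamer (ring A–J hexacosamethyl ether)
Conditions: CuI (20 mol %), picolinic acid (40 mol %), K3PO4, DMSO, 105 °C, argon; 35 (1.5 equiv)
Reagents that add atoms: none
Why: Ullmann diaryl ether coupling with the picolinic acid ligand system used for hindered phenols; the C–Br carbon of 35 has no ortho substituent and carries two meta methoxy groups, so only the phenoxide side is hindered, as in steps 3 and 7.

Step 21
Reactants: 36 permethylated decamer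
Product: 37 target decamer (CNP0255890.0), all twenty-six hydroxyls free
Conditions: BBr3 (excess), CH2Cl2, −78 °C to rt; then degassed H2O, argon; reversed-phase purification under argon
Reagents that add atoms: none
Why: Lewis-acid cleavage of aryl methyl ethers; each methoxy oxygen binds boron and bromide attacks the methyl carbon, whereas the diaryl ether oxygens have no sp3 carbon to be attacked and survive.

Compound list

1 | 5-iodo-1,2,3-trimethoxybenzene | COc1cc(I)cc(OC)c1OC | starting material
2 | 6-iodo-2,3,4-trimethoxybenzaldehyde | COc1cc(I)c(C=O)c(OC)c1OC | intermediate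
3 | 2,4,6-trimethoxybenzaldehyde | COc1cc(OC)c(C=O)c(OC)c1 | starting material
4 | 2,4,6-trimethoxyphenyl formate | COc1cc(OC)c(OC=O)c(OC)c1 | intermediate
5 | 2,4,6-trimethoxyphenol | COc1cc(OC)c(O)c(OC)c1 | intermediate
6 | 4-bromo-2,6-dimethoxybenzaldehyde | COc1cc(Br)cc(OC)c1C=O | starting material
7 | ring A–B dimer aldehyde, 2,6-dimethoxy-4-(2,4,6-trimethoxyphenoxy)benzaldehyde | COc1cc(OC)c(c(OC)c1)Oc1cc(OC)c(C=O)c(OC)c1 | intermediate
8 | ring A–B dimer formate, 2,6-dimethoxy-4-(2,4,6-trimethoxyphenoxy)phenyl formate | COc1cc(OC)c(c(OC)c1)Oc1cc(OC)c(OC=O)c(OC)c1 | intermediate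
9 | ring A–B dimer phenol, 2,6-dimethoxy-4-(2,4,6-trimethoxyphenoxy)phenol | COc1cc(OC)c(c(OC)c1)Oc1cc(OC)c(O)c(OC)c1 | intermediate
10 | ring A–C trimer aldehyde, 6-[2,6-dimethoxy-4-(2,4,6-trimethoxyphenoxy)phenoxy]-2,3,4-trimethoxybenzaldehyde | COc1cc(OC)c(c(OC)c1)Oc1cc(OC)c(c(OC)c1)Oc1cc(OC)c(OC)c(OC)c1C=O | intermediate
11 | ring A–C trimer formate (formyloxy on C2 of ring C) | COc1cc(OC)c(c(OC)c1)Oc1cc(OC)c(c(OC)c1)Oc1cc(OC)c(OC)c(OC)c1OC=O | intermediate
12 | ring A–C trimer phenol, 6-[2,6-dimethoxy-4-(2,4,6-trimethoxyphenoxy)phenoxy]-2,3,4-trimethoxyphenol | COc1cc(OC)c(c(OC)c1)Oc1cc(OC)c(c(OC)c1)Oc1cc(OC)c(OC)c(OC)c1O | intermediate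
13 | ring A–D tetramer aldehyde (CHO on C4 of ring D) | COc1cc(OC)c(c(OC)c1)Oc1cc(OC)c(c(OC)c1)Oc1cc(OC)c(OC)c(OC)c1Oc1cc(OC)c(C=O)c(OC)c1 | intermediate
14 | ring A–D tetramer formate (formyloxy on C4 of ring D) | COc1cc(OC)c(c(OC)c1)Oc1cc(OC)c(c(OC)c1)Oc1cc(OC)c(OC)c(OC)c1Oc1cc(OC)c(OC=O)c(OC)c1 | intermediate
15 | ring A–D tetramer phenol (OH on C4 of ring D) | COc1cc(OC)c(c(OC)c1)Oc1cc(OC)c(c(OC)c1)Oc1cc(OC)c(OC)c(OC)c1Oc1cc(OC)c(O)c(OC)c1 | intermediate
16 | ring A–E pentamer aldehyde (CHO on C2 of ring E) | COc1cc(OC)c(c(OC)c1)Oc1cc(OC)c(c(OC)c1)Oc1cc(OC)c(OC)c(OC)c1Oc1cc(OC)c(c(OC)c1)Oc1cc(OC)c(OC)c(OC)c1C=O | intermediate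
17 | ring A–E pentamer formate (formyloxy on C2 of ring E) | COc1cc(OC)c(c(OC)c1)Oc1cc(OC)c(c(OC)c1)Oc1cc(OC)c(OC)c(OC)c1Oc1cc(OC)c(c(OC)c1)Oc1cc(OC)c(OC)c(OC)c1OC=O | intermediate
18 | ring A–E pentamer phenol (OH on C2 of ring E) | COc1cc(OC)c(c(OC)c1)Oc1cc(OC)c(c(OC)c1)Oc1cc(OC)c(OC)c(OC)c1Oc1cc(OC)c(c(OC)c1)Oc1cc(OC)c(OC)c(OC)c1O | intermediate
19 | bromoacetaldehyde diethyl acetal (2-bromo-1,1-diethoxyethane) | CCOC(CBr)OCC | starting material
20 | ring A–E pentamer 2,2-diethoxyethyl ether (on the C2 oxygen of ring E) | COc1cc(OC)c(c(OC)c1)Oc1cc(OC)c(c(OC)c1)Oc1cc(OC)c(OC)c(OC)c1Oc1cc(OC)c(c(OC)c1)Oc1cc(OC)c(OC)c(OC)c1OCC(OCC)OCC | intermediate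
21 | ring A–E pentamer aryloxyacetaldehyde | COc1cc(OC)c(c(OC)c1)Oc1cc(OC)c(c(OC)c1)Oc1cc(OC)c(OC)c(OC)c1Oc1cc(OC)c(c(OC)c1)Oc1cc(OC)c(OC)c(OC)c1OCC=O | intermediate
22 | N,N-dimethylformamide dimethyl acetal | COC(OC)N(C)C | starting material
23 | (Z)-2-(ring A–E pentamer aryloxy)-3-(dimethylamino)prop-2-enal | COc1cc(OC)c(c(OC)c1)Oc1cc(OC)c(c(OC)c1)Oc1cc(OC)c(OC)c(OC)c1Oc1cc(OC)c(c(OC)c1)Oc1cc(OC)c(OC)c(OC)c1O/C(C=O)=C\N(C)C | intermediate
24 | 1,3-dimethoxyacetone (1,3-dimethoxypropan-2-one) | COCC(=O)COC | starting material
25 | (3E,5Z)-5-(ring A–E pentamer aryloxy)-6-(dimethylamino)-1,3-dimethoxyhexa-3,5-dien-2-one, drawn as the isomer that cyclises | COc1cc(OC)c(c(OC)c1)Oc1cc(OC)c(c(OC)c1)Oc1cc(OC)c(OC)c(OC)c1Oc1cc(OC)c(c(OC)c1)Oc1cc(OC)c(OC)c(OC)c1O/C(/C=C(/OC)C(=O)COC)=C\N(C)C | intermediate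
26 | ring A–F hexamer phenol (OH on C4 of ring F) | COc1cc(OC)c(c(OC)c1)Oc1cc(OC)c(c(OC)c1)Oc1cc(OC)c(OC)c(OC)c1Oc1cc(OC)c(c(OC)c1)Oc1cc(OC)c(OC)c(OC)c1Oc1cc(OC)c(O)c(OC)c1 | intermediate
27 | ring A–G heptamer aldehyde (CHO on C2 of ring G) | COc1cc(OC)c(c(OC)c1)Oc1cc(OC)c(c(OC)c1)Oc1cc(OC)c(OC)c(OC)c1Oc1cc(OC)c(c(OC)c1)Oc1cc(OC)c(OC)c(OC)c1Oc1cc(OC)c(c(OC)c1)Oc1cc(OC)c(OC)c(OC)c1C=O | intermediate
28 | ring A–G heptamer formate (formyloxy on C2 of ring G) | COc1cc(OC)c(c(OC)c1)Oc1cc(OC)c(c(OC)c1)Oc1cc(OC)c(OC)c(OC)c1Oc1cc(OC)c(c(OC)c1)Oc1cc(OC)c(OC)c(OC)c1Oc1cc(OC)c(c(OC)c1)Oc1cc(OC)c(OC)c(OC)c1OC=O | intermediate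
29 | ring A–G heptamer phenol (OH on C2 of ring G) | COc1cc(OC)c(c(OC)c1)Oc1cc(OC)c(c(OC)c1)Oc1cc(OC)c(OC)c(OC)c1Oc1cc(OC)c(c(OC)c1)Oc1cc(OC)c(OC)c(OC)c1Oc1cc(OC)c(c(OC)c1)Oc1cc(OC)c(OC)c(OC)c1O | intermediate
30 | 4-bromo-2,6-dimethoxyphenol | COc1cc(Br)cc(OC)c1O | starting material
31 | ring H–I dimer aldehyde, 6-(4-bromo-2,6-dimethoxyphenoxy)-2,3,4-trimethoxybenzaldehyde | COc1cc(Br)cc(OC)c1Oc1cc(OC)c(OC)c(OC)c1C=O | intermediate
32 | ring H–I dimer formate, 6-(4-bromo-2,6-dimethoxyphenoxy)-2,3,4-trimethoxyphenyl formate | COc1cc(Br)cc(OC)c1Oc1cc(OC)c(OC)c(OC)c1OC=O | intermediate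
33 | ring H–I dimer phenol, 6-(4-bromo-2,6-dimethoxyphenoxy)-2,3,4-trimethoxyphenol | COc1cc(Br)cc(OC)c1Oc1cc(OC)c(OC)c(OC)c1O | intermediate
34 | 3,4,5-trimethoxyphenylboronic acid | COc1cc(cc(OC)c1OC)B(O)O | starting material
35 | ring H–J trimer bromide, 5-bromo-1,3-dimethoxy-2-[3,4,5-trimethoxy-2-(3,4,5-trimethoxyphenoxy)phenoxy]benzene | COc1cc(Br)cc(OC)c1Oc1cc(OC)c(OC)c(OC)c1Oc1cc(OC)c(OC)c(OC)c1 | intermediate
36 | permethylated decamer (ring A–J hexacosamethyl ether) | COc1cc(OC)c(c(OC)c1)Oc1cc(OC)c(c(OC)c1)Oc1cc(OC)c(OC)c(OC)c1Oc1cc(OC)c(c(OC)c1)Oc1cc(OC)c(OC)c(OC)c1Oc1cc(OC)c(c(OC)c1)Oc1cc(OC)c(OC)c(OC)c1Oc1cc(OC)c(c(OC)c1)Oc1cc(OC)c(OC)c(OC)c1Oc1cc(OC)c(OC)c(OC)c1 | intermediate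
37 | target decamer CNP0255890.0 (no stereocentres) | Oc1cc(O)c(Oc2cc(O)c(Oc3cc(O)c(O)c(O)c3Oc3cc(O)c(Oc4cc(O)c(O)c(O)c4Oc4cc(O)c(Oc5cc(O)c(O)c(O)c5Oc5cc(O)c(Oc6cc(O)c(O)c(O)c6Oc6cc(O)c(O)c(O)c6)c(O)c5)c(O)c4)c(O)c3)c(O)c2)c(O)c1 | target

Total step count: 21. Longest linear sequence: 17 steps (steps 2 to 16, then 20 and 21, counted from 3); step 1 and steps 17 to 19 are side branches.

Steps least certain to work

Step 14 (key step). The formyl group of 23 is a vinylogous formamide and a weak electrophile, so enolate addition may be slower than the self-aldol reaction of 24, or the sequence may stall at the open-chain stage if the second enolisation is slow. The fallback raises the electrophilicity of the three-carbon unit and sets out from 23. Heating 23 with dimethylammonium tetrafluoroborate in ethanol should convert it into the vinamidinium salt 2-(ring A–E pentamer aryloxy)-1,3-bis(dimethylamino)trimethinium tetrafluoroborate F1. Treatment of F1 with 24 and t-BuOK in THF should then give the same dienone 25 by attack at an iminium carbon and close to 26, where the route is rejoined.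

Step 20. Activation of the C–Br bond of 35 by a copper phenoxide that has two ortho substituents may be slow, so that hydrodebromination of 35 and degradation of the phenoxide of 29 at 105 °C compete. The fallback reverses the polarity of the aryl partner and sets out from 35. Miyaura borylation (bis(pinacolato)diboron, Pd(dppf)Cl2, KOAc, dioxane, 90 °C) should give the ring H–J trimer pinacol boronate F2. Oxidative cleavage of the pinacol ester (NaIO4, NH4OAc, acetone–water) should give the ring H–J trimer boronic acid F3, which is joined to 29 by Chan–Lam coupling (Cu(OAc)2, pyridine, 4 Å MS, CH2Cl2, rt) to return to 36.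

Step 21. Cleavage of twenty-six ethers may stop short when partly demethylated aryl borates precipitate, and the free polyphenol may be lost to air oxidation during aqueous work-up and chromatography. The fallback changes the isolation and sets out from 36. After the BBr3 treatment and a methanol quench the crude polyphenol is acetylated (Ac2O, pyridine, DMAP) to the decamer hexacosaacetate F4, which is stable and can be purified on silica. Transesterification with catalytic HCl in degassed methanol under argon then returns the route to 37.

Step 12. The liberated α-aryloxy aldehyde may alkylate the electron-rich rings (ring A first) under acid catalysis or self-condense. The fallback avoids acid and sets out from 18. Alkylation with 2-bromo-N-methoxy-N-methylacetamide (K2CO3, DMF, 60 °C) should give the ring A–E pentamer 2-aryloxy-N-methoxy-N-methylacetamide F5. Reduction with i-Bu2AlH in THF at −78 °C and a tartrate work-up should release 21, where the route is rejoined.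

Step 19. Coupling at a phenol flanked by an aryloxy and a methoxy group may be slow enough that protodeboronation and homocoupling consume 34. The fallback uses a metal-free aryl transfer and sets out from 33. Oxidation of 1 with mCPBA and TsOH·H2O in acetonitrile, followed by 1,3,5-trimethoxybenzene, should give (3,4,5-trimethoxyphenyl)(2,4,6-trimethoxyphenyl)iodonium tosylate F6. Phenol 33 with F6 and K2CO3 in toluene at 50 °C should give 35 by ligand coupling at trivalent iodine, the 2,4,6-trimethoxyphenyl group staying on iodine.

Further compounds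

F1 | step 14 | 2-(ring A–E pentamer aryloxy)-1,3-bis(dimethylamino)trimethinium tetrafluoroborate | COc1cc(OC)c(c(OC)c1)Oc1cc(OC)c(c(OC)c1)Oc1cc(OC)c(OC)c(OC)c1Oc1cc(OC)c(c(OC)c1)Oc1cc(OC)c(OC)c(OC)c1O/C(/C=[N+](C)C)=C\N(C)C.F[B-](F)(F)F
F2 | step 20 | ring H–J trimer pinacol boronate | COc1cc(cc(OC)c1Oc1cc(OC)c(OC)c(OC)c1Oc1cc(OC)c(OC)c(OC)c1)B1OC(C)(C)C(C)(C)O1
F3 | step 20 | ring H–J trimer boronic acid | COc1cc(cc(OC)c1Oc1cc(OC)c(OC)c(OC)c1Oc1cc(OC)c(OC)c(OC)c1)B(O)O
F4 | step 21 | decamer hexacosaacetate | CC(=O)Oc1cc(OC(C)=O)c(c(OC(C)=O)c1)Oc1cc(OC(C)=O)c(c(OC(C)=O)c1)Oc1cc(OC(C)=O)c(OC(C)=O)c(OC(C)=O)c1Oc1cc(OC(C)=O)c(c(OC(C)=O)c1)Oc1cc(OC(C)=O)c(OC(C)=O)c(OC(C)=O)c1Oc1cc(OC(C)=O)c(c(OC(C)=O)c1)Oc1cc(OC(C)=O)c(OC(C)=O)c(OC(C)=O)c1Oc1cc(OC(C)=O)c(c(OC(C)=O)c1)Oc1cc(OC(C)=O)c(OC(C)=O)c(OC(C)=O)c1Oc1cc(OC(C)=O)c(OC(C)=O)c(OC(C)=O)c1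
F5 | step 12 | ring A–E pentamer 2-aryloxy-N-methoxy-N-methylacetamide | COc1cc(OC)c(c(OC)c1)Oc1cc(OC)c(c(OC)c1)Oc1cc(OC)c(OC)c(OC)c1Oc1cc(OC)c(c(OC)c1)Oc1cc(OC)c(OC)c(OC)c1OCC(=O)N(C)OC
F6 | step 19 | (3,4,5-trimethoxyphenyl)(2,4,6-trimethoxyphenyl)iodonium tosylate | COc1cc(cc(OC)c1OC)[I+]c1c(OC)cc(OC)cc1OC.Cc1ccc(cc1)S([O-])(=O)=O
A1 | alternative 1 | cyclopentadienylruthenium η6 complex of 2,5-dichloro-1,3-dimethoxybenzene, hexafluorophosphate, written as separated ions | COc1cc(Cl)cc(OC)c1Cl.[Ru+2].c1cc[cH-]c1.F[P-](F)(F)(F)(F)F
A2 | alternative 1 | ring I–J dimer phenol, 3,4,5-trimethoxy-2-(3,4,5-trimethoxyphenoxy)phenol | COc1cc(O)c(Oc2cc(OC)c(OC)c(OC)c2)c(OC)c1OC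
A3 | alternative 1 | permethylated decamer bound η6 through ring H to cyclopentadienylruthenium hexafluorophosphate, written as separated ions | COc1cc(OC)c(c(OC)c1)Oc1cc(OC)c(c(OC)c1)Oc1cc(OC)c(OC)c(OC)c1Oc1cc(OC)c(c(OC)c1)Oc1cc(OC)c(OC)c(OC)c1Oc1cc(OC)c(c(OC)c1)Oc1cc(OC)c(OC)c(OC)c1Oc1cc(OC)c(c(OC)c1)Oc1cc(OC)c(OC)c(OC)c1Oc1cc(OC)c(OC)c(OC)c1.[Ru+2].c1cc[cH-]c1.F[P-](F)(F)(F)(F)F
A4 | alternative 2 | racemic 4-hydroxy-2,3-dimethoxy-4-{1-[2,6-dimethoxy-4-(2,4,6-trimethoxyphenoxy)phenoxy]vinyl}cyclobut-2-en-1-one | COC1=C(OC)C(O)(C(=C)Oc2c(OC)cc(Oc3c(OC)cc(OC)cc3OC)cc2OC)C1=O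
A5 | alternative 2 | ring A–C trimer hydroquinone with free hydroxyls on C2 and C5 of ring C | COc1cc(OC)c(c(OC)c1)Oc1cc(OC)c(c(OC)c1)Oc1cc(O)c(OC)c(OC)c1O
A6 | alternative 3 | dimethyl 2-(ring B–J nonamer aryloxy)malonate | COC(=O)C(Oc1cc(OC)c(c(OC)c1)Oc1cc(OC)c(OC)c(OC)c1Oc1cc(OC)c(c(OC)c1)Oc1cc(OC)c(OC)c(OC)c1Oc1cc(OC)c(c(OC)c1)Oc1cc(OC)c(OC)c(OC)c1Oc1cc(OC)c(c(OC)c1)Oc1cc(OC)c(OC)c(OC)c1Oc1cc(OC)c(OC)c(OC)c1)C(=O)OC
A7 | alternative 3 | dimethyl 3-oxopentanedioate | COC(=O)CC(=O)CC(=O)OC
A8 | alternative 3 | decamer with ring A as dimethyl 5-aryloxy-2,4,6-trihydroxyisophthalate | COC(=O)c2c(O)c(Oc1cc(OC)c(c(OC)c1)Oc1cc(OC)c(OC)c(OC)c1Oc1cc(OC)c(c(OC)c1)Oc1cc(OC)c(OC)c(OC)c1Oc1cc(OC)c(c(OC)c1)Oc1cc(OC)c(OC)c(OC)c1Oc1cc(OC)c(c(OC)c1)Oc1cc(OC)c(OC)c(OC)c1Oc1cc(OC)c(OC)c(OC)c1)c(O)c(C(=O)OC)c2O
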